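**Plan**

- Numbering: ring O1, C2 (C=O), C3 (Me), C4 (OMe), C5, C6; side chain C7 (carbinol) to C15. Enabling feature: the carbinol carbon C7 sits directly on C6 of the 2-pyrone ring and is conjugated with the lactone carbonyl through C6=C5–C4=C3–C2=O. A C7 carbanion is therefore a dienolate, and the homoallylic array HO–C7–C8(Me)–C9(Me)=C10 is what a [2,3]-Wittig shift of a C7–O–C10 ether leaves behind.
- Retrosynthesis: first the silyl group on O–C14; then the C7–C8 bond, back to a pyron-6-ylmethyl ether on O–C10 of a C10–C9(Me)=C8H–Me unit; then O–C7 (bromomethylpyrone plus C8–C15 alcohol); then C12=C13 (Wittig olefination); then C10–C11 (aldol).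
- Forward: the pyrone ring is purchased ready-made and only its C6 methyl is functionalised, so no ring is built. The chain grows C10–C11, then C12=C13, then the O–C7 tether, and last C7–C8 by the sigmatropic shift.
- Stereochemistry: C10 and C11 come from an Evans syn aldol with the (R)-benzyloxazolidinone; C11 stays and C10 is used up as the chirality donor. C14 comes from a CBS reduction and 12E from a stabilised ylide. C7, C8 and 9E come from suprafacial transfer of the C10 configuration across the E-tiglyl alkene.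

Key step: step 15

Remark on the chemistry: the target locants C2 to C15 are used for the same atoms in every intermediate, and the lithiated pyrone is treated as its O-lithium dienolate.

**Route**

Step 1
Reactants: 1 4-hydroxy-3,6-dimethyl-2H-pyran-2-one
Product: 2 4-methoxy-3,6-dimethyl-2H-pyran-2-one
Conditions: Me2SO4, K2CO3, acetone, reflux
Reagents that add atoms: dimethyl sulfate, COS(=O)(=O)OC
Why: O-alkylation of the vinylogous acid with dimethyl sulfate under carbonate (Williamson-type) is the standard entry to the 4-methoxy-2-pyrone tautomer, and no stereocentre is involved.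

Step 2
Reactants: 2 4-methoxy-3,6-dimethyl-2H-pyran-2-one
Product: 3 4-methoxy-3-methyl-2-oxo-2H-pyran-6-carbaldehyde
Conditions: SeO2, 1,4-dioxane, 160 °C, sealed tube
Reagents that add atoms: selenium dioxide, O=[Se]=O
Why: Riley oxidation with SeO2 should attack the C6 methyl, which lies at the vinylogous terminus of the dienoate and is the activated methyl of 6-methyl-4-methoxy-2-pyrones, and should stop at the aldehyde.

Step 3
Reactants: 3 4-methoxy-3-methyl-2-oxo-2H-pyran-6-carbaldehyde
Product: 4 6-(hydroxymethyl)-4-methoxy-3-methyl-2H-pyran-2-one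
Conditions: NaBH4, MeOH/THF, 0 °C
Reagents that add atoms: none
Why: Chemoselective borohydride reduction of the aldehyde at 0 °C should leave the conjugated lactone untouched.

Step 4
Reactants: 4 6-(hydroxymethyl)-4-methoxy-3-methyl-2H-pyran-2-one
Product: 5 6-(bromomethyl)-4-methoxy-3-methyl-2H-pyran-2-one
Conditions: CBr4, PPh3, CH2Cl2, 0 °C
Reagents that add atoms: carbon tetrabromide, BrC(Br)(Br)Br
Why: The Appel reaction converts the primary alcohol into the bromide under neutral conditions that the pyrone tolerates.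

Step 5
Reactants: 6 (R)-4-benzyl-3-propionyloxazolidin-2-one; 7 tiglic aldehyde, (E)-2-methylbut-2-enal
Product: 9 (R)-4-benzyl-3-[(2R,3R,4E)-3-hydroxy-2,4-dimethylhex-4-enoyl]oxazolidin-2-one, via Z-dibutylboron enolate 8 (not isolated)
Conditions: Bu2BOTf, Et3N, CH2Cl2, 0 °C; then 7, −78 to 0 °C; pH 7 buffer, MeOH, H2O2
Reagents that add atoms: none
Why: In this Evans syn aldol the Z-boron enolate 8 should react through a closed chair transition state on the enolate face away from the benzyl group of the (R)-auxiliary, which sets C11 (R) and C10 (R) in a syn relationship.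

Step 6
Reactants: 9 (R)-4-benzyl-3-[(2R,3R,4E)-3-hydroxy-2,4-dimethylhex-4-enoyl]oxazolidin-2-one
Product: 10 (2R,3R,4E)-3-hydroxy-N-methoxy-N,2,4-trimethylhex-4-enamide
Conditions: MeNHOMe·HCl, AlMe3, CH2Cl2, −20 to 0 °C; aq. potassium sodium tartrate
Reagents that add atoms: N,O-dimethylhydroxylamine hydrochloride, CNOC.Cl
Why: Weinreb transamidation with the aluminium amide should cleave the exocyclic imide carbonyl selectively, assisted by the free β-hydroxyl, and leave both stereocentres untouched.

Step 7
Reactants: 10 (2R,3R,4E)-3-hydroxy-N-methoxy-N,2,4-trimethylhex-4-enamide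
Product: 11 (2R,3R,4E)-N-methoxy-N,2,4-trimethyl-3-(triethylsilyloxy)hex-4-enamide
Conditions: TESCl, imidazole, DMF, 0 °C to rt
Reagents that add atoms: chlorotriethylsilane, CC[Si](Cl)(CC)CC
Why: Silylation of the secondary allylic hydroxyl blocks retro-aldol and elimination pathways in the aldehyde and enone that follow.

Step 8
Reactants: 11 (2R,3R,4E)-N-methoxy-N,2,4-trimethyl-3-(triethylsilyloxy)hex-4-enamide
Product: 12 (2R,3R,4E)-2,4-dimethyl-3-(triethylsilyloxy)hex-4-enal
Conditions: DIBAL-H (i-Bu2AlH), THF, −78 °C; aq. potassium sodium tartrate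
Reagents that add atoms: none
Why: Hydride reduction of a Weinreb amide stops at the aldehyde because the chelated tetrahedral intermediate collapses only on work-up, and the low temperature protects the α-stereocentre C11.

Step 9
Reactants: 13 3-bromobutan-2-one (racemic)
Product: 15 3-(triphenylphosphoranylidene)butan-2-one, via phosphonium bromide 14 (not isolated)
Conditions: PPh3, CHCl3, reflux; then 2 M aq. NaOH, CH2Cl2, rt
Reagents that add atoms: triphenylphosphine, c1ccc(cc1)P(c1ccccc1)c1ccccc1
Why: SN2 quaternisation of PPh3 by the α-bromo ketone and deprotonation of the acidic phosphonium salt 14 with aqueous base give the ketone-stabilised ylide.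

Step 10
Reactants: 12 (2R,3R,4E)-2,4-dimethyl-3-(triethylsilyloxy)hex-4-enal; 15 3-(triphenylphosphoranylidene)butan-2-one
Product: 16 (3E,5S,6R,7E)-3,5,7-trimethyl-6-(triethylsilyloxy)nona-3,7-dien-2-one
Conditions: toluene, 90 °C
Reagents that add atoms: none
Why: Wittig olefination with an α-methyl, ketone-stabilised ylide is under thermodynamic control and should give the 12E trisubstituted enone, while the weakly basic ylide should leave C11 intact.

Step 11
Reactants: 16 (3E,5S,6R,7E)-3,5,7-trimethyl-6-(triethylsilyloxy)nona-3,7-dien-2-one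
Product: 17 (2R,3E,5S,6R,7E)-3,5,7-trimethyl-6-(triethylsilyloxy)nona-3,7-dien-2-ol
Conditions: (S)-2-methyl-CBS-oxazaborolidine (0.2 equiv), catecholborane, toluene, −78 °C; MeOH quench
Reagents that add atoms: none
Why: In this Corey–Bakshi–Shibata reduction the (S)-oxazaborolidine should bind the ketone with the methyl group as the small and the alkenyl group as the large substituent and deliver hydride to the face that gives 14R, and catecholborane at low temperature avoids hydroboration and 1,4-reduction.

Step 12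
Reactants: 17 (2R,3E,5S,6R,7E)-3,5,7-trimethyl-6-(triethylsilyloxy)nona-3,7-dien-2-ol
Product: 18 (2E,4R,5S,6E,8R)-8-(tert-butyldimethylsilyloxy)-3,5,7-trimethyl-4-(triethylsilyloxy)nona-2,6-diene
Conditions: TBSCl, imidazole, DMF, rt
Reagents that add atoms: tert-butyldimethylsilyl chloride, CC(C)(C)[Si](C)(C)Cl
Why: Standard silylation of the secondary allylic alcohol installs an ether that should survive mild acid, silver salts and a lithium amide.

Step 13
Reactants: 18 (2E,4R,5S,6E,8R)-8-(tert-butyldimethylsilyloxy)-3,5,7-trimethyl-4-(triethylsilyloxy)nona-2,6-diene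
Product: 19 (2E,4R,5S,6E,8R)-8-(tert-butyldimethylsilyloxy)-3,5,7-trimethylnona-2,6-dien-4-ol
Conditions: PPTS (cat.), MeOH/CH2Cl2, 0 °C
Reagents that add atoms: none
Why: Acid-catalysed methanolysis cleaves a triethylsilyl ether far faster than a tert-butyldimethylsilyl ether, so only the C10 hydroxyl should be set free.

Step 14
Reactants: 5 6-(bromomethyl)-4-methoxy-3-methyl-2H-pyran-2-one; 19 (2E,4R,5S,6E,8R)-8-(tert-butyldimethylsilyloxy)-3,5,7-trimethylnona-2,6-dien-4-ol
Product: 20 6-({[(2E,4R,5S,6E,8R)-8-(tert-butyldimethylsilyloxy)-3,5,7-trimethylnona-2,6-dien-4-yl]oxy}methyl)-4-methoxy-3-methyl-2H-pyran-2-one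
Conditions: Ag2O, 5 (2 equiv), 4 Å molecular sieves, CH2Cl2, dark, rt to 40 °C
Reagents that add atoms: none
Why: In this silver-oxide variant of the Williamson etherification the silver ion assists departure of bromide from the activated primary position while the oxide takes up the proton, so no free alkoxide meets the base-sensitive pyrone and the untouched C10 centre keeps its R configuration.

Step 15
Reactants: 20 6-({[(2E,4R,5S,6E,8R)-8-(tert-butyldimethylsilyloxy)-3,5,7-trimethylnona-2,6-dien-4-yl]oxy}methyl)-4-methoxy-3-methyl-2H-pyran-2-one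
Product: 22 6-[(1S,2S,3E,5R,6E,8R)-8-(tert-butyldimethylsilyloxy)-1-hydroxy-2,3,5,7-tetramethylnona-3,6-dien-1-yl]-4-methoxy-3-methyl-2H-pyran-2-one, via lithium dienolate 21 (not isolated)
Conditions: LDA (LiN(i-Pr)2, 1.2 equiv), THF, −78 to −30 °C; aq. NH4Cl
Reagents that add atoms: none
Why: Proposed new method: LDA should remove a C7 proton of 20, the only position that is both α to the ether oxygen and vinylogously α to the lactone carbonyl through C6=C5–C4=C3–C2=O, and the dienolate 21 should then bond from C7 to C8 through a five-membered envelope transition state while the O–C10 bond breaks and the double bond moves from C8=C9 to C9=C10. The closest known reaction types are [2,3]-Wittig rearrangements of allyl heteroarylmethyl and fluorenyl ethers and of α-allyloxy ester or ketone enolates, together with the familiar lateral lithiation of 6-alkyl-4-methoxy-2-pyrones; what is untested is a 2-pyrone as the anion-stabilising group. No ring is closed, since the five-membered array exists only in the transition state and the ether tether ends as the C6–C7–C8 carbon link. C8 (S) is controlled by the 10R centre, because C7 is delivered to the alkene face from which the oxygen leaves (suprafacial transfer) with the C11 branch pseudo-equatorial on C10, and that same arrangement fixes the new alkene as 9E. C7 (S) is controlled by the exo placement of the pyrone together with the E geometry of the C8=C9 bond, which gives the anti C7/C8 pair. The step needs the concerted [2,3] path to beat the radical [1,2] shift and a Claisen-type [3,3] shift onto ring carbon C6, which low temperature and the cost of breaking the pyrone conjugation at a quaternary centre should ensure, and it needs the exo/pseudo-equatorial transition state, which is favoured because an endo pyrone runs into the C9 methyl and a pseudo-axial C11 chain runs into the exo pyrone.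

Step 16
Reactants: 22 6-[(1S,2S,3E,5R,6E,8R)-8-(tert-butyldimethylsilyloxy)-1-hydroxy-2,3,5,7-tetramethylnona-3,6-dien-1-yl]-4-methoxy-3-methyl-2H-pyran-2-one
Product: 23 6-[(1S,2S,3E,5R,6E,8R)-1,8-dihydroxy-2,3,5,7-tetramethylnona-3,6-dien-1-yl]-4-methoxy-3-methyl-2H-pyran-2-one
Conditions: HF·pyridine, pyridine, THF, 0 °C to rt
Reagents that add atoms: none
Why: Fluoride-mediated desilylation under buffered, non-basic conditions should remove the TBS group without harming the pyrone or the two allylic carbinols.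

**Compound list**

1 | 4-hydroxy-3,6-dimethyl-2H-pyran-2-one | Cc1cc(O)c(C)c(=O)o1 | starting material
2 | 4-methoxy-3,6-dimethyl-2H-pyran-2-one | COc1cc(C)oc(=O)c1C | intermediate
3 | 4-methoxy-3-methyl-2-oxo-2H-pyran-6-carbaldehyde | COc1cc(C=O)oc(=O)c1C | intermediate
4 | 6-(hydroxymethyl)-4-methoxy-3-methyl-2H-pyran-2-one | COc1cc(CO)oc(=O)c1C | intermediate
5 | 6-(bromomethyl)-4-methoxy-3-methyl-2H-pyran-2-one | COc1cc(CBr)oc(=O)c1C | intermediate
6 | (R)-4-benzyl-3-propionyloxazolidin-2-one | CCC(=O)N1[C@H](Cc2ccccc2)COC1=O | starting material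
7 | tiglic aldehyde, (E)-2-methylbut-2-enal | C/C=C(\C)C=O | starting material
8 | Z-dibutylboron enolate of 6 (not isolated) | C/C=C(\OB(CCCC)CCCC)N1[C@H](Cc2ccccc2)COC1=O | intermediate
9 | (R)-4-benzyl-3-[(2R,3R,4E)-3-hydroxy-2,4-dimethylhex-4-enoyl]oxazolidin-2-one | C/C=C(\C)[C@H](O)[C@@H](C)C(=O)N1[C@H](Cc2ccccc2)COC1=O | intermediate
10 | (2R,3R,4E)-3-hydroxy-N-methoxy-N,2,4-trimethylhex-4-enamide | C/C=C(\C)[C@H](O)[C@@H](C)C(=O)N(C)OC | intermediate
11 | (2R,3R,4E)-N-methoxy-N,2,4-trimethyl-3-(triethylsilyloxy)hex-4-enamide | C/C=C(\C)[C@H](O[Si](CC)(CC)CC)[C@@H](C)C(=O)N(C)OC | intermediate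
12 | (2R,3R,4E)-2,4-dimethyl-3-(triethylsilyloxy)hex-4-enal | C/C=C(\C)[C@H](O[Si](CC)(CC)CC)[C@@H](C)C=O | intermediate
13 | 3-bromobutan-2-one (racemic) | CC(Br)C(C)=O | starting material
14 | (3-oxobutan-2-yl)triphenylphosphonium bromide (not isolated) | CC(=O)C(C)[P+](c1ccccc1)(c1ccccc1)c1ccccc1.[Br-] | intermediate
15 | 3-(triphenylphosphoranylidene)butan-2-one | CC(=O)C(C)=P(c1ccccc1)(c1ccccc1)c1ccccc1 | intermediate
16 | (3E,5S,6R,7E)-3,5,7-trimethyl-6-(triethylsilyloxy)nona-3,7-dien-2-one | C/C=C(\C)[C@H](O[Si](CC)(CC)CC)[C@@H](C)/C=C(\C)C(C)=O | intermediate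
17 | (2R,3E,5S,6R,7E)-3,5,7-trimethyl-6-(triethylsilyloxy)nona-3,7-dien-2-ol | C/C=C(\C)[C@H](O[Si](CC)(CC)CC)[C@@H](C)/C=C(\C)[C@@H](C)O | intermediate
18 | (2E,4R,5S,6E,8R)-8-(tert-butyldimethylsilyloxy)-3,5,7-trimethyl-4-(triethylsilyloxy)nona-2,6-diene | C/C=C(\C)[C@H](O[Si](CC)(CC)CC)[C@@H](C)/C=C(\C)[C@@H](C)O[Si](C)(C)C(C)(C)C | intermediate
19 | (2E,4R,5S,6E,8R)-8-(tert-butyldimethylsilyloxy)-3,5,7-trimethylnona-2,6-dien-4-ol | C/C=C(\C)[C@H](O)[C@@H](C)/C=C(\C)[C@@H](C)O[Si](C)(C)C(C)(C)C | intermediate
20 | 6-({[(2E,4R,5S,6E,8R)-8-(tert-butyldimethylsilyloxy)-3,5,7-trimethylnona-2,6-dien-4-yl]oxy}methyl)-4-methoxy-3-methyl-2H-pyran-2-one | C/C=C(\C)[C@H](OCc1cc(OC)c(C)c(=O)o1)[C@@H](C)/C=C(\C)[C@@H](C)O[Si](C)(C)C(C)(C)C | intermediate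
21 | O-lithium dienolate of 20, exocyclic C6=C7 (not isolated) | C/C=C(\C)[C@H](OC=C1C=C(OC)C(C)=C(O[Li])O1)[C@@H](C)/C=C(\C)[C@@H](C)O[Si](C)(C)C(C)(C)C | intermediate
22 | 6-[(1S,2S,3E,5R,6E,8R)-8-(tert-butyldimethylsilyloxy)-1-hydroxy-2,3,5,7-tetramethylnona-3,6-dien-1-yl]-4-methoxy-3-methyl-2H-pyran-2-one | COc1cc([C@@H](O)[C@@H](C)/C(C)=C/[C@@H](C)/C=C(\C)[C@@H](C)O[Si](C)(C)C(C)(C)C)oc(=O)c1C | intermediate
23 | 6-[(1S,2S,3E,5R,6E,8R)-1,8-dihydroxy-2,3,5,7-tetramethylnona-3,6-dien-1-yl]-4-methoxy-3-methyl-2H-pyran-2-one (CNP0511955.1) | COc1cc([C@@H](O)[C@@H](C)/C(C)=C/[C@@H](C)/C=C(\C)[C@@H](C)O)oc(=O)c1C | target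

**Step count and risks**

Total step count: 16. Longest linear sequence: 11 steps (steps 5, 6, 7, 8, 10, 11, 12, 13, 14, 15, 16, from 6 and 7). Steps 1 to 4 and step 9 are side branches.

Steps most likely to fail:

1. Step 15 (proposed new method). The C7 anion may leave the concerted path through a radical [1,2] migration, a Claisen-type shift onto C6 or breakdown of the lithiated pyrone. The shift may also lose stereochemical discipline. The C11 branch can escape its gauche contact with the C9 methyl by turning pseudo-axial, which would give the 9Z alkene together with the C8 epimer, and an endo pyrone would give the 7R carbinol. The fallback uses known chemistry, sets out from alcohol 19 and comes back at target 23. It keeps the C10-to-C8 chirality transfer but carries it with the well-precedented propargyl variant of the [2,3]-Wittig rearrangement, and then builds the pyrone on the alkyne. Alcohol 19 is alkylated (NaH, propargyl bromide, Bu4NI, THF) to the propargyl ether F1. Treatment with n-BuLi (2.2 equiv, THF, −78 °C) forms the dianion, which should rearrange with E-to-anti selectivity to the alkynyl carbinol F2. Silylation (TBSOTf, 2,6-lutidine) gives the bis-silyl enyne F3, and n-BuLi followed by DMF gives the ynal F4. Addition of the lithium enolate of tert-butyl propionate gives the β-hydroxy ester F5, as a mixture at two centres that are erased later. Dess–Martin periodinane oxidises F5 to the alkynyl β-keto ester F6. Ph3PAuCl/AgSbF6 (cat.) in MeNO2/AcOH should trigger 6-endo-dig attack of the ester carbonyl on C6 with loss of isobutene to give the 4-hydroxy-2-pyrone F7. Me2SO4/K2CO3 gives the 4-methoxy-2-pyrone F8, and HF·pyridine removes both silyl groups to give 23.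

2. Step 14. The hindered secondary hydroxyl at C10 may be alkylated so slowly that bromide 5 is lost to hydrolysis or self-condensation on the silver oxide surface, or silver-assisted ionisation of the allylic C10–O bond may scramble the carbinol. The fallback sets out from alcohol 19 and aldehyde 3 and comes back at ether 20. Alcohol 19 is silylated (TMSCl, Et3N, CH2Cl2) to the trimethylsilyl ether F9. F9 is then combined with aldehyde 3 and Et3SiH under catalytic TMSOTf (CH2Cl2, −78 °C). Reductive etherification through the mixed silyl acetal and the oxocarbenium ion should give 20 without base and without a halide electrophile.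

3. Step 11. Facial selectivity at C14 may be poor, since the catalyst must tell a methyl from a branched alkenyl group without help from the remote centres, and the C14 epimers may be hard to separate. Competing 1,4-reduction or hydroboration is a second failure mode. The fallback sets out from enone 16 and comes back at alcohol 17. Luche reduction (NaBH4, CeCl3·7H2O, MeOH, −40 °C) gives the C14 epimer mixture F10. Immobilised Candida antarctica lipase B with vinyl acetate should acylate the 14R epimer selectively to the acetate F11 and leave the 14S alcohol F12. After separation, F12 is inverted to more F11 by a Mitsunobu reaction (AcOH, PPh3, DIAD). Methanolysis of F11 (K2CO3, MeOH, 0 °C) returns 17.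

Further compounds
F1 | step 15 | (2E,4R,5S,6E,8R)-8-(tert-butyldimethylsilyloxy)-3,5,7-trimethyl-4-(prop-2-yn-1-yloxy)nona-2,6-diene | C/C=C(\C)[C@H](OCC#C)[C@@H](C)/C=C(\C)[C@@H](C)O[Si](C)(C)C(C)(C)C
F2 | step 15 | (3S,4S,5E,7R,8E,10R)-10-(tert-butyldimethylsilyloxy)-4,5,7,9-tetramethylundeca-5,8-dien-1-yn-3-ol | C#C[C@@H](O)[C@@H](C)/C(C)=C/[C@@H](C)/C=C(\C)[C@@H](C)O[Si](C)(C)C(C)(C)C
F3 | step 15 | (3S,4S,5E,7R,8E,10R)-3,10-bis(tert-butyldimethylsilyloxy)-4,5,7,9-tetramethylundeca-5,8-dien-1-yne | C#C[C@@H](O[Si](C)(C)C(C)(C)C)[C@@H](C)/C(C)=C/[C@@H](C)/C=C(\C)[C@@H](C)O[Si](C)(C)C(C)(C)C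
F4 | step 15 | (4S,5S,6E,8R,9E,11R)-4,11-bis(tert-butyldimethylsilyloxy)-5,6,8,10-tetramethyldodeca-6,9-dien-2-ynal | O=CC#C[C@@H](O[Si](C)(C)C(C)(C)C)[C@@H](C)/C(C)=C/[C@@H](C)/C=C(\C)[C@@H](C)O[Si](C)(C)C(C)(C)C
F5 | step 15 | tert-butyl 3-hydroxy-2-methyl-4-ynoate from F4 and tert-butyl propionate (mixture at C2 and C3 of the ester) | CC(C(=O)OC(C)(C)C)C(O)C#C[C@@H](O[Si](C)(C)C(C)(C)C)[C@@H](C)/C(C)=C/[C@@H](C)/C=C(\C)[C@@H](C)O[Si](C)(C)C(C)(C)C
F6 | step 15 | tert-butyl 2-methyl-3-oxo-4-ynoate from oxidation of F5 | CC(C(=O)OC(C)(C)C)C(=O)C#C[C@@H](O[Si](C)(C)C(C)(C)C)[C@@H](C)/C(C)=C/[C@@H](C)/C=C(\C)[C@@H](C)O[Si](C)(C)C(C)(C)C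
F7 | step 15 | 6-[(1S,2S,3E,5R,6E,8R)-1,8-bis(tert-butyldimethylsilyloxy)-2,3,5,7-tetramethylnona-3,6-dien-1-yl]-4-hydroxy-3-methyl-2H-pyran-2-one | Cc1c(O)cc([C@@H](O[Si](C)(C)C(C)(C)C)[C@@H](C)/C(C)=C/[C@@H](C)/C=C(\C)[C@@H](C)O[Si](C)(C)C(C)(C)C)oc1=O
F8 | step 15 | 6-[(1S,2S,3E,5R,6E,8R)-1,8-bis(tert-butyldimethylsilyloxy)-2,3,5,7-tetramethylnona-3,6-dien-1-yl]-4-methoxy-3-methyl-2H-pyran-2-one | COc1cc([C@@H](O[Si](C)(C)C(C)(C)C)[C@@H](C)/C(C)=C/[C@@H](C)/C=C(\C)[C@@H](C)O[Si](C)(C)C(C)(C)C)oc(=O)c1C
F9 | step 14 | (2E,4R,5S,6E,8R)-8-(tert-butyldimethylsilyloxy)-3,5,7-trimethyl-4-(trimethylsilyloxy)nona-2,6-diene | C/C=C(\C)[C@H](O[Si](C)(C)C)[C@@H](C)/C=C(\C)[C@@H](C)O[Si](C)(C)C(C)(C)C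
F10 | step 11 | (3E,5S,6R,7E)-3,5,7-trimethyl-6-(triethylsilyloxy)nona-3,7-dien-2-ol, mixture of C2 epimers | C/C=C(\C)[C@H](O[Si](CC)(CC)CC)[C@@H](C)/C=C(\C)C(C)O
F11 | step 11 | (2R,3E,5S,6R,7E)-3,5,7-trimethyl-6-(triethylsilyloxy)nona-3,7-dien-2-yl acetate | C/C=C(\C)[C@H](O[Si](CC)(CC)CC)[C@@H](C)/C=C(\C)[C@@H](C)OC(C)=O
F12 | step 11 | (2S,3E,5S,6R,7E)-3,5,7-trimethyl-6-(triethylsilyloxy)nona-3,7-dien-2-ol | C/C=C(\C)[C@H](O[Si](CC)(CC)CC)[C@@H](C)/C=C(\C)[C@H](C)O
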